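**Retrosynthetic overview**

1. The target is reached from a 5,7‑di‑O‑benzyl‑8‑O‑MOM flavonol by O3‑methylation, MOM removal, O8‑acylation with isovaleryl chloride and hydrogenolysis of both benzyl ethers.
2. Ring C of that flavonol comes from KOH‑induced ring expansion of an aurone dibromide (forming O1–C2 and C3–O), and the dibromide from Br2 addition to the (Z)‑aurone.
3. The aurone comes from Hg(OAc)2 oxidative cyclization of a 2'‑hydroxychalcone, itself a Claisen–Schmidt product of a pentasubstituted 2‑hydroxyacetophenone and 4‑methoxybenzaldehyde.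
4. The acetophenone comes from 2,4,6‑trihydroxyacetophenone by dibenzylation, Elbs oxidation and methylation (C5–OMe), ortho‑formylation and Dakin oxidation (C3–OH), and chelation‑controlled MOM protection. Ring A is bought, ring B arrives with the aldehyde, the five‑membered furanone is closed first and then expanded to the pyranone ring C.
5. Feature: the pyranone ring C, O1–C2(aryl)=C3(O)–C4(=O), is a constitutional isomer of a 2‑benzylidene‑benzofuran‑3‑one. The C5 oxygen on ring A, peri to C4=O, sends oxidative closures of the chalcone to that five‑membered ring, so the aurone is made on purpose and ring‑expanded. Ring A is substituted at C5–C8, so bromine can only add to the exocyclic alkene.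

Key step: step 10

Remark: in the acetophenone names C1 carries the acetyl group. Dibromide 14 is drawn as the racemic anti adduct of the (Z)‑aurone; a diastereomer mixture would serve equally, because both sp3 carbons become sp2 in step 10.

**Route**

Step 1
Reactants: 1 2,4,6‑trihydroxyacetophenone
Product: 2 4,6‑bis(benzyloxy)‑2‑hydroxyacetophenone
Conditions: BnBr (2.1 equiv), K2CO3, DMF, rt
Reagents that add atoms: benzyl bromide, BrCc1ccccc1
Why: Williamson etherification; the para hydroxyl and one of the two equivalent ortho hydroxyls are alkylated, while the remaining ortho hydroxyl is held in a hydrogen bond to the acetyl carbonyl and should resist a third benzylation.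

Step 2
Reactants: 2 4,6‑bis(benzyloxy)‑2‑hydroxyacetophenone
Product: 4 4,6‑bis(benzyloxy)‑2,5‑dihydroxyacetophenone, via aryl sulfate 3 (not isolated)
Conditions: K2S2O8 (1.1 equiv), 10% aq NaOH, pyridine, 15 °C; then HCl to pH 1, 80 °C, N2
Reagents that add atoms: potassium peroxodisulfate, [K+].[K+].[O-]S(=O)(=O)OOS(=O)(=O)[O-]
Why: Elbs persulfate oxidation; the phenoxide should attack peroxodisulfate through C5, para to the free hydroxyl, and hot dilute acid cleaves the S–O bond of the aryl sulfate to leave the new phenol.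

Step 3
Reactants: 4 4,6‑bis(benzyloxy)‑2,5‑dihydroxyacetophenone
Product: 5 4,6‑bis(benzyloxy)‑2‑hydroxy‑5‑methoxyacetophenone
Conditions: MeI (1.05 equiv), K2CO3, acetone, 40 °C
Reagents that add atoms: iodomethane, CI
Why: Williamson methylation with one equivalent should take the free 5‑OH, because the 2‑OH is chelated to the acetyl group and much less nucleophilic.

Step 4
Reactants: 5 4,6‑bis(benzyloxy)‑2‑hydroxy‑5‑methoxyacetophenone
Product: 7 3‑acetyl‑4,6‑bis(benzyloxy)‑2‑hydroxy‑5‑methoxybenzaldehyde, via hydroxymethyl phenol 6 (not isolated)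
Conditions: MgCl2 (2 equiv), Et3N (4 equiv), (CH2O)n (6 equiv), MeCN, reflux; then 1 M HCl
Reagents that add atoms: paraformaldehyde (as formaldehyde), C=O
Why: Magnesium phenoxide‑directed ortho‑formylation (Casnati–Skattebøl type); C3 is the only unsubstituted ring carbon and lies ortho to the phenol, and the hydroxymethyl adduct is oxidized in the flask by hydride transfer to a second formaldehyde.

Step 5
Reactants: 7 3‑acetyl‑4,6‑bis(benzyloxy)‑2‑hydroxy‑5‑methoxybenzaldehyde
Product: 9 4,6‑bis(benzyloxy)‑2,3‑dihydroxy‑5‑methoxyacetophenone, via aryl formate 8 (not isolated)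
Conditions: 30% H2O2 (1.1 equiv), 1 M NaOH, THF, 0 °C, N2; then 1 M HCl
Reagents that add atoms: hydrogen peroxide, OO
Why: Dakin oxidation; the ortho‑hydroxy aldehyde should react with hydroperoxide far faster than the hindered, chelated methyl ketone, and aryl migration gives a formate that is saponified at once.

Step 6
Reactants: 9 4,6‑bis(benzyloxy)‑2,3‑dihydroxy‑5‑methoxyacetophenone
Product: 10 4,6‑bis(benzyloxy)‑2‑hydroxy‑5‑methoxy‑3‑(methoxymethoxy)acetophenone
Conditions: MOMCl (1.1 equiv), K2CO3, acetone, 0 °C to rt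
Reagents that add atoms: chloromethyl methyl ether, COCCl
Why: Chelation‑controlled Williamson‑type O‑alkylation; the 2‑OH is hydrogen‑bonded to the ketone, so MOMCl should etherify only the 3‑OH.

Step 7
Reactants: 10 4,6‑bis(benzyloxy)‑2‑hydroxy‑5‑methoxy‑3‑(methoxymethoxy)acetophenone; 11 4‑methoxybenzaldehyde
Product: 12 (E)‑1‑[4,6‑bis(benzyloxy)‑2‑hydroxy‑5‑methoxy‑3‑(methoxymethoxy)phenyl]‑3‑(4‑methoxyphenyl)prop‑2‑en‑1‑one
Conditions: 50% aq KOH, EtOH, rt
Reagents that add atoms: none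
Why: Claisen–Schmidt aldol condensation; the methyl ketone enolate adds to the non‑enolizable aldehyde and dehydration gives the (E)‑enone, with every protecting group stable to base.

Step 8
Reactants: 12 the 2'‑hydroxychalcone
Product: 13 (Z)‑4,6‑bis(benzyloxy)‑5‑methoxy‑2‑(4‑methoxybenzylidene)‑7‑(methoxymethoxy)benzofuran‑3(2H)‑one
Conditions: Hg(OAc)2 (1.2 equiv), pyridine, 110 °C
Reagents that add atoms: none
Why: Oxidative cyclization of a 2'‑hydroxychalcone with Hg(OAc)2 (aurone synthesis); the phenol oxygen closes 5‑exo onto the α‑carbon of the mercury‑activated alkene, and loss of elemental mercury leaves the thermodynamically preferred (Z)‑benzylidene benzofuranone.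

Step 9
Reactants: 13 the (Z)‑aurone
Product: 14 rac‑(2R)‑4,6‑bis(benzyloxy)‑2‑bromo‑2‑[(S)‑bromo(4‑methoxyphenyl)methyl]‑5‑methoxy‑7‑(methoxymethoxy)benzofuran‑3(2H)‑one
Conditions: Br2 (1.05 equiv), CHCl3, 0 °C, dark
Reagents that add atoms: bromine, BrBr
Why: Electrophilic addition of bromine to the exocyclic alkene; anti addition through the bromonium ion would give the racemic (2R*,αS*) dibromide, and ring A has no free position for nuclear bromination.

Step 10
Reactants: 14 the aurone dibromide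
Product: 17 5,7‑bis(benzyloxy)‑3‑hydroxy‑6‑methoxy‑2‑(4‑methoxyphenyl)‑8‑(methoxymethoxy)‑4H‑chromen‑4‑one, via ring‑opened bromo diketone 15 (not isolated), via chromanedione 16 (not isolated)
Conditions: KOH (0.5 M aq, 5 equiv), 1,4‑dioxane, 0 °C to rt; then AcOH
Reagents that add atoms: potassium hydroxide, [K+].[OH-]
Why: Auwers flavonol synthesis: hydroxide should replace the tertiary bromide at C2, which is both an α‑bromo ether and an α‑bromo ketone, and the resulting hemiketal should open to the phenoxide of the aryl 1,2‑diketone 15. The phenoxide then displaces the benzylic bromide in a 6‑exo‑tet O‑alkylation that closes the pyranone ring C and forms O1–C2, giving chromanedione 16, whose C3 oxygen is the one delivered by hydroxide. Enolization of 16 to the flavonolate is irreversible in base and removes both sp3 centres, so no stereocentre has to be controlled. The selectivity needed is six‑membered reclosure instead of return to the five‑membered hemiketal; it should be secured by the 4‑methoxyphenyl group, which makes the benzylic C–Br bond very labile toward the internal phenoxide, by the irreversible aromatization, and by the alcohol‑free medium, which avoids solvolysis of that bromide to an ether.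

Step 11
Reactants: 17 the flavonol
Product: 18 5,7‑bis(benzyloxy)‑3,6‑dimethoxy‑2‑(4‑methoxyphenyl)‑8‑(methoxymethoxy)‑4H‑chromen‑4‑one
Conditions: MeI, K2CO3, DMF, rt
Reagents that add atoms: iodomethane, CI
Why: Williamson methylation of the acidic 3‑hydroxyl, the only free hydroxyl in 17.

Step 12
Reactants: 18 the 3‑O‑methyl flavone
Product: 19 5,7‑bis(benzyloxy)‑8‑hydroxy‑3,6‑dimethoxy‑2‑(4‑methoxyphenyl)‑4H‑chromen‑4‑one
Conditions: 3 M HCl, MeOH/THF, 40 °C
Reagents that add atoms: none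
Why: Acid‑catalysed acetal cleavage of the MOM ether by transacetalization to methanol; benzyl and methyl ethers should be stable to dilute HCl at this temperature.

Step 13
Reactants: 19 the 8‑hydroxyflavone; 20 isovaleryl chloride
Product: 21 5,7‑bis(benzyloxy)‑3,6‑dimethoxy‑2‑(4‑methoxyphenyl)‑4‑oxo‑4H‑chromen‑8‑yl 3‑methylbutanoate
Conditions: Et3N, DMAP (cat.), CH2Cl2, 0 °C to rt
Reagents that add atoms: none
Why: DMAP‑catalysed O‑acylation (nucleophilic catalysis) of the only free phenol.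

Step 14
Reactants: 21 the dibenzyl ester
Product: 22 5,7‑dihydroxy‑3,6‑dimethoxy‑2‑(4‑methoxyphenyl)‑4‑oxo‑4H‑chromen‑8‑yl 3‑methylbutanoate (target)
Conditions: H2 (1 atm), 10% Pd/C, EtOAc, rt
Reagents that add atoms: none
Why: Catalytic hydrogenolysis of both benzyl ethers under neutral, aprotic conditions, which should leave the aryl ester, the methyl ethers and the tetrasubstituted C2=C3 bond untouched and supplies no base for an O8‑to‑O7 acyl shift.

**Compound list**

1 | 2,4,6‑trihydroxyacetophenone | CC(=O)c1c(O)cc(O)cc1O | starting material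
2 | 4,6‑bis(benzyloxy)‑2‑hydroxyacetophenone | CC(=O)c1c(O)cc(OCc2ccccc2)cc1OCc1ccccc1 | intermediate
3 | potassium 3‑acetyl‑2,6‑bis(benzyloxy)‑4‑hydroxyphenyl sulfate | CC(=O)c1c(O)cc(OCc2ccccc2)c(OS(=O)(=O)[O-])c1OCc1ccccc1.[K+] | intermediate
4 | 4,6‑bis(benzyloxy)‑2,5‑dihydroxyacetophenone | CC(=O)c1c(O)cc(OCc2ccccc2)c(O)c1OCc1ccccc1 | intermediate
5 | 4,6‑bis(benzyloxy)‑2‑hydroxy‑5‑methoxyacetophenone | CC(=O)c1c(O)cc(OCc2ccccc2)c(OC)c1OCc1ccccc1 | intermediate
6 | 4,6‑bis(benzyloxy)‑2‑hydroxy‑3‑(hydroxymethyl)‑5‑methoxyacetophenone | CC(=O)c1c(O)c(CO)c(OCc2ccccc2)c(OC)c1OCc1ccccc1 | intermediate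
7 | 3‑acetyl‑4,6‑bis(benzyloxy)‑2‑hydroxy‑5‑methoxybenzaldehyde | CC(=O)c1c(O)c(C=O)c(OCc2ccccc2)c(OC)c1OCc1ccccc1 | intermediate
8 | 3‑acetyl‑4,6‑bis(benzyloxy)‑2‑hydroxy‑5‑methoxyphenyl formate | CC(=O)c1c(O)c(OC=O)c(OCc2ccccc2)c(OC)c1OCc1ccccc1 | intermediate
9 | 4,6‑bis(benzyloxy)‑2,3‑dihydroxy‑5‑methoxyacetophenone | CC(=O)c1c(O)c(O)c(OCc2ccccc2)c(OC)c1OCc1ccccc1 | intermediate
10 | 4,6‑bis(benzyloxy)‑2‑hydroxy‑5‑methoxy‑3‑(methoxymethoxy)acetophenone | CC(=O)c1c(O)c(OCOC)c(OCc2ccccc2)c(OC)c1OCc1ccccc1 | intermediate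
11 | 4‑methoxybenzaldehyde | COc1ccc(C=O)cc1 | starting material
12 | (E)‑1‑[4,6‑bis(benzyloxy)‑2‑hydroxy‑5‑methoxy‑3‑(methoxymethoxy)phenyl]‑3‑(4‑methoxyphenyl)prop‑2‑en‑1‑one | COc1ccc(/C=C/C(=O)c2c(O)c(OCOC)c(OCc3ccccc3)c(OC)c2OCc2ccccc2)cc1 | intermediate
13 | (Z)‑4,6‑bis(benzyloxy)‑5‑methoxy‑2‑(4‑methoxybenzylidene)‑7‑(methoxymethoxy)benzofuran‑3(2H)‑one | COc1ccc(/C=C2\Oc3c(OCOC)c(OCc4ccccc4)c(OC)c(OCc4ccccc4)c3C2=O)cc1 | intermediate
14 | rac‑(2R)‑4,6‑bis(benzyloxy)‑2‑bromo‑2‑[(S)‑bromo(4‑methoxyphenyl)methyl]‑5‑methoxy‑7‑(methoxymethoxy)benzofuran‑3(2H)‑one (one enantiomer drawn) | COc1ccc([C@H](Br)[C@@]2(Br)Oc3c(OCOC)c(OCc4ccccc4)c(OC)c(OCc4ccccc4)c3C2=O)cc1 | intermediate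
15 | 1‑[4,6‑bis(benzyloxy)‑2‑hydroxy‑5‑methoxy‑3‑(methoxymethoxy)phenyl]‑3‑bromo‑3‑(4‑methoxyphenyl)propane‑1,2‑dione (racemic, one enantiomer drawn; phenoxide in the flask) | COc1ccc([C@H](Br)C(=O)C(=O)c2c(O)c(OCOC)c(OCc3ccccc3)c(OC)c2OCc2ccccc2)cc1 | intermediate
16 | 5,7‑bis(benzyloxy)‑6‑methoxy‑2‑(4‑methoxyphenyl)‑8‑(methoxymethoxy)chromane‑3,4‑dione (racemic, one enantiomer drawn) | COc1ccc([C@H]2Oc3c(OCOC)c(OCc4ccccc4)c(OC)c(OCc4ccccc4)c3C(=O)C2=O)cc1 | intermediate
17 | 5,7‑bis(benzyloxy)‑3‑hydroxy‑6‑methoxy‑2‑(4‑methoxyphenyl)‑8‑(methoxymethoxy)‑4H‑chromen‑4‑one | COc1ccc(-c2oc3c(OCOC)c(OCc4ccccc4)c(OC)c(OCc4ccccc4)c3c(=O)c2O)cc1 | intermediate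
18 | 5,7‑bis(benzyloxy)‑3,6‑dimethoxy‑2‑(4‑methoxyphenyl)‑8‑(methoxymethoxy)‑4H‑chromen‑4‑one | COc1ccc(-c2oc3c(OCOC)c(OCc4ccccc4)c(OC)c(OCc4ccccc4)c3c(=O)c2OC)cc1 | intermediate
19 | 5,7‑bis(benzyloxy)‑8‑hydroxy‑3,6‑dimethoxy‑2‑(4‑methoxyphenyl)‑4H‑chromen‑4‑one | COc1ccc(-c2oc3c(O)c(OCc4ccccc4)c(OC)c(OCc4ccccc4)c3c(=O)c2OC)cc1 | intermediate
20 | isovaleryl chloride (3‑methylbutanoyl chloride) | CC(C)CC(=O)Cl | starting material
21 | 5,7‑bis(benzyloxy)‑3,6‑dimethoxy‑2‑(4‑methoxyphenyl)‑4‑oxo‑4H‑chromen‑8‑yl 3‑methylbutanoate | COc1ccc(-c2oc3c(OC(=O)CC(C)C)c(OCc4ccccc4)c(OC)c(OCc4ccccc4)c3c(=O)c2OC)cc1 | intermediate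
22 | 5,7,8‑trihydroxy‑3,6,4'‑trimethoxyflavone 8‑isovalerate | COc1ccc(-c2oc3c(OC(=O)CC(C)C)c(O)c(OC)c(O)c3c(=O)c2OC)cc1 | target

**Step count**

Total: 14 steps. Longest linear sequence: 14 steps, from 1 to 22.

**Steps most likely to fail**

1. Step 10. The ring‑opened phenoxide may close back onto the C2 ketone and lose HBr or bromine, returning material to the benzylidene benzofuranone series, or the labile benzylic bromide may be hydrolysed before the O‑alkylation. The fallback sets out from chalcone 12 and returns at flavonol 17. NaOAc in refluxing EtOH should isomerize 12 by oxa‑Michael closure to rac‑5,7‑bis(benzyloxy)‑6‑methoxy‑2‑(4‑methoxyphenyl)‑8‑(methoxymethoxy)chroman‑4‑one F1. DDQ in refluxing dioxane should dehydrogenate this to 5,7‑bis(benzyloxy)‑6‑methoxy‑2‑(4‑methoxyphenyl)‑8‑(methoxymethoxy)‑4H‑chromen‑4‑one F2. LiN(iPr)2 in THF at −78 °C should metalate C3, and B(OMe)3 should trap the anion as dimethyl [5,7‑bis(benzyloxy)‑6‑methoxy‑2‑(4‑methoxyphenyl)‑8‑(methoxymethoxy)‑4‑oxo‑4H‑chromen‑3‑yl]boronate F3. H2O2/AcOH then oxidizes the C–B bond to give 17.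

2. Step 4. Formylation at the flanked C3 may stall, or formaldehyde may react at the acetyl methyl group by aldol addition. The fallback sets out from 5 and returns at catechol 9. NBS in MeCN at 0 °C should brominate the only free ring position to give 4,6‑bis(benzyloxy)‑3‑bromo‑2‑hydroxy‑5‑methoxyacetophenone F4. Ullmann‑type hydroxylation (CuI, 8‑hydroxyquinoline, KOH, DMSO/H2O, 100 °C, then acid) should replace bromine by hydroxyl and give 9 directly, so the Dakin step is also bypassed.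

3. Step 2. Persulfate oxidations often convert poorly; the hydroquinone may be over‑oxidized, and a benzyl ether may be lost during the hot acid hydrolysis of the sulfate. The fallback sets out from 2 and returns at 4. Teuber oxidation with ON(SO3K)2 (Fremy's salt) in KH2PO4‑buffered acetone/H2O at rt should oxidize the position para to the phenol to give 2‑acetyl‑3,5‑bis(benzyloxy)‑1,4‑benzoquinone F5. Aqueous Na2S2O4 in EtOAc should reduce it to hydroquinone 4.

**Further compounds**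

F1 | step 10 | rac‑5,7‑bis(benzyloxy)‑6‑methoxy‑2‑(4‑methoxyphenyl)‑8‑(methoxymethoxy)chroman‑4‑one (one enantiomer drawn) | COc1ccc([C@@H]2CC(=O)c3c(OCc4ccccc4)c(OC)c(OCc4ccccc4)c(OCOC)c3O2)cc1
F2 | step 10 | 5,7‑bis(benzyloxy)‑6‑methoxy‑2‑(4‑methoxyphenyl)‑8‑(methoxymethoxy)‑4H‑chromen‑4‑one | COc1ccc(-c2cc(=O)c3c(OCc4ccccc4)c(OC)c(OCc4ccccc4)c(OCOC)c3o2)cc1
F3 | step 10 | dimethyl [5,7‑bis(benzyloxy)‑6‑methoxy‑2‑(4‑methoxyphenyl)‑8‑(methoxymethoxy)‑4‑oxo‑4H‑chromen‑3‑yl]boronate | COc1ccc(-c2oc3c(OCOC)c(OCc4ccccc4)c(OC)c(OCc4ccccc4)c3c(=O)c2B(OC)OC)cc1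
F4 | step 4 | 4,6‑bis(benzyloxy)‑3‑bromo‑2‑hydroxy‑5‑methoxyacetophenone | CC(=O)c1c(O)c(Br)c(OCc2ccccc2)c(OC)c1OCc1ccccc1
F5 | step 2 | 2‑acetyl‑3,5‑bis(benzyloxy)‑1,4‑benzoquinone | CC(=O)C1=C(OCc2ccccc2)C(=O)C(OCc2ccccc2)=CC1=O
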